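The earlier runs and the new flask were computed with constants of no real substance, and the scatter is random.

In the grey run, target held per starting material lost stood at 0.667 at the first reading; that is below one, so I suspected that some target had gone on and taken starting material with it.

- grey: starting material 0.50 M; reagent 1.2 equiv; second substrate 1 equiv; third substrate 1 equiv; the very flask that is asked about, followed so far
- flask: starting material 0.50 M; reagent 1.20 equiv; second substrate 1.00 equiv; third substrate 1.00 equiv; time 15 d

grey run (percent of the starting material charged)

| time / d | target / % | starting material / % |
|---|---|---|
| 0.0556 | 12 | 82 |
| 0.125 | 21 | 74 |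
| 0.250 | 25 | 65 |
| 0.500 | 17 | 53 |
| 1.04 | 11 | 45 |
| 2.00 | 2 | 39 |
| 5.00 | 0 | 35 |

(readings scatter by 2 percentage points)

- time, not beyond 15 d, at which the flask holds most target
- the amount of target, in percent of the starting material charged, at that time
- the first time at which target reaches 11%, in the same percent



I therefore followed the remainder, starting material minus target, in fractions of the charge. Making one target lowers it twice over, while a target consuming one starting material leaves it unchanged. These are the grey readings, with the fall per day since the reading before, the first row counted from the charge:

| Time | Remainder | Fall |
|---|---|---|
| 0.0556 d | 70.0% | 5.40 d⁻¹ |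
| 0.125 d | 53.0% | 2.45 d⁻¹ |
| 0.250 d | 40.0% | 1.04 d⁻¹ |
| 0.500 d | 36.0% | 0.160 d⁻¹ |

As read, with the scatter in each difference, the fall slowed by factors of 2.20, 2.36 and 6.50. The 4 readings from 0.500 d on average 35.5% and show no trend beyond the scatter, while target sank to 0%. So I reckoned the target ever made at 32.2% of the charge. At one reagent per target, that is the share of the charged reagent taken by the starting material (a selectivity measure), 26.9%, about a quarter.

Replacing the early curve by its mean, I took half the first fall, 2.70 d⁻¹, as the mean rate of making target up to the first reading. At that rate the target made reaches 11% in 0.979 h, and I took this as my time for the target held, setting aside the target lost meanwhile.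

The forecast gave 25% at 0.2 d and 1.2 h for the level, on the ground that “The early rise is slightly concave”, a later time than mine.

The flask gave 22.3% at 0.228 d and reached the level at 0.939 h.

    second substrate + reagent → second product (k = 0.430 M⁻¹ h⁻¹)
    starting material + reagent → target (k = 0.270 M⁻¹ h⁻¹)
    third substrate + reagent → third product (k = 0.330 M⁻¹ h⁻¹)
    starting material + target → side product (k = 0.180 M⁻¹ h⁻¹)

The flask's remainder stood at 34.9% at 1.50 d and at 34.9% at 15.0 d, and its final state gives a share of 27.1%. The neighbouring flask, charged with 1.70 equiv of second substrate, ended with 0% target and 49.5% starting material. So that neighbour made 25.2% target in total, and its share of reagent was 21.0%, lower than the 26.9% read from the grey run. Its best target was 18.3%.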